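**Retrosynthetic overview**

1. The target comes from a fully benzylated 5-O-galloyl chroman by one hydrogenolysis; the ester comes from a C5 phenol, and the phenol from a C5 bromide.
2. Key disconnection O1–C8a: O1 (on C8a) and O5 (on C5) sit on the two A-ring carbons that flank C4a. An A ring with bromine on both lets the C2 hydroxyl close the pyran ring onto either one, and the surviving bromine is then at C5.
3. Open-chain precursor: the C2 stereocentre comes from chelation-controlled reduction of an α-benzyloxy aryl ketone, and the C1′–C2 bond from an aryl Grignard plus a Weinreb amide.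
4. The C3 stereocentre and the C3–C4 bond come from alkylation of a chiral glycolate imide with a 2,6-dibromobenzylic bromide, itself made by lithiation/formylation of 1-(benzyloxy)-3,5-dibromobenzene.
5. Ring order: the three benzene rings are bought; the pyran ring is the only ring formed (step 10).

Key step: step 10

Remark: the C3 oxygen is carried as a benzyl ether, so the last hydrogenolysis frees all seven hydroxyls at once and no acid step touches the aryl gallate; the compounds marked as starting materials are taken to be purchasable.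

**Route**

Step 1
Reactants: 1 3,5-dibromophenol; 2 benzyl bromide
Product: 3 1-(benzyloxy)-3,5-dibromobenzene
Conditions: K2CO3, DMF, 60 °C
Reagents that add atoms: none
Why: Williamson ether synthesis, the phenoxide being the only nucleophile present.

Step 2
Reactants: 3 1-(benzyloxy)-3,5-dibromobenzene
Product: 5 4-(benzyloxy)-2,6-dibromobenzaldehyde, via aryllithium 4 (not isolated)
Conditions: LDA, THF, −78 °C; DMF, −78 °C; aq. NH4Cl
Reagents that add atoms: N,N-dimethylformamide, CN(C)C=O
Why: The ring proton flanked by the two bromines is the most acidic one, so the amide base lithiates there without Br/Li exchange (ortho-metalation/formylation), and the aryllithium is kept at −78 °C to prevent loss of LiBr to an aryne.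

Step 3
Reactants: 5 4-(benzyloxy)-2,6-dibromobenzaldehyde
Product: 6 [4-(benzyloxy)-2,6-dibromophenyl]methanol
Conditions: NaBH4, MeOH/THF, 0 °C
Reagents that add atoms: none
Why: Borohydride reduction of an aldehyde, which leaves aryl bromides and the benzyl ether untouched.

Step 4
Reactants: 6 [4-(benzyloxy)-2,6-dibromophenyl]methanol
Product: 7 5-(benzyloxy)-1,3-dibromo-2-(bromomethyl)benzene
Conditions: PBr3, CH2Cl2, 0 °C
Reagents that add atoms: phosphorus tribromide, BrP(Br)Br
Why: Conversion of a benzylic alcohol into the bromide through its phosphite ester (SN2 by bromide), under which the aryl benzyl ether is stable at 0 °C.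

Step 5
Reactants: 8 (R)-4-benzyl-1,3-oxazolidin-2-one; 9 (benzyloxy)acetyl chloride
Product: 10 (4R)-4-benzyl-3-[(benzyloxy)acetyl]-1,3-oxazolidin-2-one
Conditions: Et3N, DMAP (cat.), CH2Cl2, 0 °C → rt
Reagents that add atoms: none
Why: DMAP-catalysed N-acylation of the oxazolidinone by the acid chloride, a standard preparation of Evans imides.

Step 6
Reactants: 10 (4R)-4-benzyl-3-[(benzyloxy)acetyl]-1,3-oxazolidin-2-one; 7 5-(benzyloxy)-1,3-dibromo-2-(bromomethyl)benzene
Product: 12 (4R)-4-benzyl-3-[(2S)-2-(benzyloxy)-3-[4-(benzyloxy)-2,6-dibromophenyl]propanoyl]-1,3-oxazolidin-2-one, via sodium Z-enolate 11 (not isolated)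
Conditions: NaHMDS, THF, −78 °C; then 7, −78 → −40 °C
Reagents that add atoms: none
Why: Evans-type glycolate alkylation in which the chelated sodium Z-enolate is shielded on one face by the C4 benzyl group of the (R)-auxiliary, so the benzylic bromide adds from the other face and sets the 2S centre (C3 of the target).

Step 7
Reactants: 12 (4R)-4-benzyl-3-[(2S)-2-(benzyloxy)-3-[4-(benzyloxy)-2,6-dibromophenyl]propanoyl]-1,3-oxazolidin-2-one
Product: 13 (2S)-2-(benzyloxy)-3-[4-(benzyloxy)-2,6-dibromophenyl]-N-methoxy-N-methylpropanamide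
Conditions: MeNH(OMe)·HCl, AlMe3, CH2Cl2, 0 °C → rt; aq. HCl work-up
Reagents that add atoms: N,O-dimethylhydroxylamine hydrochloride, CNOC.Cl
Why: Weinreb transamination, in which the non-basic aluminium amide attacks the exocyclic imide carbonyl and releases the auxiliary without epimerising the α-alkoxy centre.

Step 8
Reactants: 13 (2S)-2-(benzyloxy)-3-[4-(benzyloxy)-2,6-dibromophenyl]-N-methoxy-N-methylpropanamide; 14 4-bromo-1,2-bis(benzyloxy)benzene
Product: 16 (2S)-2-(benzyloxy)-3-[4-(benzyloxy)-2,6-dibromophenyl]-1-[3,4-bis(benzyloxy)phenyl]propan-1-one, via arylmagnesium bromide 15 (not isolated)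
Conditions: Mg, THF, reflux (14 → 15); then 13, THF, 0 °C; aq. NH4Cl
Reagents that add atoms: none
Why: Grignard addition to a Weinreb amide stops at the ketone because the magnesium chelate of the tetrahedral adduct survives until the quench, which also keeps the α-centre from enolising, and an arylmagnesium halide does not exchange with the aryl bromides at 0 °C.

Step 9
Reactants: 16 (2S)-2-(benzyloxy)-3-[4-(benzyloxy)-2,6-dibromophenyl]-1-[3,4-bis(benzyloxy)phenyl]propan-1-one
Product: 17 (1R,2S)-2-(benzyloxy)-3-[4-(benzyloxy)-2,6-dibromophenyl]-1-[3,4-bis(benzyloxy)phenyl]propan-1-ol (1,2-anti)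
Conditions: Zn(BH4)2 (from ZnCl2 + NaBH4), Et2O/THF, −30 → 0 °C
Reagents that add atoms: none
Why: Cram-chelate reduction, in which zinc bridges the carbonyl oxygen and the α-benzyloxy oxygen and hydride adds to the face opposite the CH2Ar group, giving the anti (1R,2S) alcohol (C2 of the target).

Step 10
Reactants: 17 (1R,2S)-2-(benzyloxy)-3-[4-(benzyloxy)-2,6-dibromophenyl]-1-[3,4-bis(benzyloxy)phenyl]propan-1-ol
Product: 18 (2R,3S)-3,7-bis(benzyloxy)-2-[3,4-bis(benzyloxy)phenyl]-5-bromo-3,4-dihydro-2H-chromene (2,3-trans)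
Conditions: CuI (10 mol%), 3,4,7,8-tetramethyl-1,10-phenanthroline (20 mol%), Cs2CO3, toluene (0.02 M), 110 °C, Ar
Reagents that add atoms: none
Why: Ullmann-type intramolecular C–O coupling in which the copper(I) alkoxide of the benzylic hydroxyl inserts into one of the two ortho C–Br bonds and C–O reductive elimination from the seven-membered aryl–copper(III)–alkoxide forms O1–C8a. The closest known reactions are copper/phenanthroline etherifications of aryl bromides with secondary alcohols and their intramolecular versions that give chromans. The pyran ring closes as a six-membered ring by ipso attack of the tethered oxygen on the aryl carbon (exo with respect to the breaking C–Br bond). No stereocentre is formed: the carbinol C–O bond is never broken, so C2 keeps its R configuration, and the C3 ether centre is not involved. Ring size is secured because the C3 oxygen is a benzyl ether and the benzylic hydroxyl is the only nucleophile; the choice of bromide is moot because rotation about the C4–C4a bond makes the two C–Br bonds homotopic, so either closure gives the same 5-bromo-7-benzyloxy chroman. Coupling of the second bromide with another molecule is held back by dilution.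

Step 11
Reactants: 18 (2R,3S)-3,7-bis(benzyloxy)-2-[3,4-bis(benzyloxy)phenyl]-5-bromo-3,4-dihydro-2H-chromene
Product: 19 (2R,3S)-3,7-bis(benzyloxy)-2-[3,4-bis(benzyloxy)phenyl]-3,4-dihydro-2H-chromen-5-ol
Conditions: Pd2(dba)3 (2 mol%), t-BuXPhos (8 mol%), KOH, 1,4-dioxane/H2O, 100 °C; then aq. HCl to pH 5
Reagents that add atoms: potassium hydroxide, [K+].[OH-]
Why: Palladium-catalysed hydroxylation of an aryl bromide (oxidative addition, bromide/hydroxide exchange, C–O reductive elimination driven by the bulky biaryl phosphine), with no base-sensitive group or acidic stereocentre in the substrate.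

Step 12
Reactants: 19 (2R,3S)-3,7-bis(benzyloxy)-2-[3,4-bis(benzyloxy)phenyl]-3,4-dihydro-2H-chromen-5-ol; 20 3,4,5-tris(benzyloxy)benzoic acid
Product: 21 (2R,3S)-3,7-bis(benzyloxy)-2-[3,4-bis(benzyloxy)phenyl]-3,4-dihydro-2H-chromen-5-yl 3,4,5-tris(benzyloxy)benzoate
Conditions: EDC·HCl, DMAP, CH2Cl2, rt
Reagents that add atoms: none
Why: Steglich esterification, in which the carbodiimide-activated acid is transferred by DMAP to the C5 phenol, the only free hydroxyl in the molecule.

Step 13
Reactants: 21 (2R,3S)-3,7-bis(benzyloxy)-2-[3,4-bis(benzyloxy)phenyl]-3,4-dihydro-2H-chromen-5-yl 3,4,5-tris(benzyloxy)benzoate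
Product: 22 catechin 5-O-gallate, (2R,3S)-2-(3,4-dihydroxyphenyl)-3,7-dihydroxy-3,4-dihydro-2H-chromen-5-yl 3,4,5-trihydroxybenzoate
Conditions: H2 (1 atm), 20% Pd(OH)2/C, THF/MeOH, rt
Reagents that add atoms: none
Why: Hydrogenolysis of the six aryl benzyl ethers and the C3 alkyl benzyl ether over Pearlman's catalyst, which should leave the aryl ester and the cyclic C2–O1 bond intact if the reaction is stopped once uptake ends.

**Compound list**

1 | 3,5-dibromophenol | Oc1cc(Br)cc(Br)c1 | starting material
2 | benzyl bromide | BrCc1ccccc1 | starting material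
3 | 1-(benzyloxy)-3,5-dibromobenzene | Brc1cc(Br)cc(OCc2ccccc2)c1 | intermediate
4 | [4-(benzyloxy)-2,6-dibromophenyl]lithium | [Li]c1c(Br)cc(OCc2ccccc2)cc1Br | intermediate (not isolated)
5 | 4-(benzyloxy)-2,6-dibromobenzaldehyde | O=Cc1c(Br)cc(OCc2ccccc2)cc1Br | intermediate
6 | [4-(benzyloxy)-2,6-dibromophenyl]methanol | OCc1c(Br)cc(OCc2ccccc2)cc1Br | intermediate
7 | 5-(benzyloxy)-1,3-dibromo-2-(bromomethyl)benzene | BrCc1c(Br)cc(OCc2ccccc2)cc1Br | intermediate
8 | (R)-4-benzyl-1,3-oxazolidin-2-one | O=C1OC[C@@H](Cc2ccccc2)N1 | starting material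
9 | (benzyloxy)acetyl chloride | O=C(Cl)COCc1ccccc1 | starting material
10 | (4R)-4-benzyl-3-[(benzyloxy)acetyl]-1,3-oxazolidin-2-one | O=C1OC[C@@H](Cc2ccccc2)N1C(=O)COCc1ccccc1 | intermediate
11 | sodium (Z)-enolate of 10 | O=C1OC[C@@H](Cc2ccccc2)N1/C(O[Na])=C/OCc1ccccc1 | intermediate (not isolated)
12 | (4R)-4-benzyl-3-[(2S)-2-(benzyloxy)-3-[4-(benzyloxy)-2,6-dibromophenyl]propanoyl]-1,3-oxazolidin-2-one | O=C1OC[C@@H](Cc2ccccc2)N1C(=O)[C@@H](OCc1ccccc1)Cc1c(Br)cc(OCc2ccccc2)cc1Br | intermediate
13 | (2S)-2-(benzyloxy)-3-[4-(benzyloxy)-2,6-dibromophenyl]-N-methoxy-N-methylpropanamide | CON(C)C(=O)[C@@H](OCc1ccccc1)Cc1c(Br)cc(OCc2ccccc2)cc1Br | intermediate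
14 | 4-bromo-1,2-bis(benzyloxy)benzene | Brc1ccc(OCc2ccccc2)c(OCc2ccccc2)c1 | starting material
15 | [3,4-bis(benzyloxy)phenyl]magnesium bromide | Br[Mg]c1ccc(OCc2ccccc2)c(OCc2ccccc2)c1 | intermediate (not isolated)
16 | (2S)-2-(benzyloxy)-3-[4-(benzyloxy)-2,6-dibromophenyl]-1-[3,4-bis(benzyloxy)phenyl]propan-1-one | O=C(c1ccc(OCc2ccccc2)c(OCc2ccccc2)c1)[C@@H](OCc1ccccc1)Cc1c(Br)cc(OCc2ccccc2)cc1Br | intermediate
17 | (1R,2S)-2-(benzyloxy)-3-[4-(benzyloxy)-2,6-dibromophenyl]-1-[3,4-bis(benzyloxy)phenyl]propan-1-ol | Brc1cc(OCc2ccccc2)cc(Br)c1C[C@H](OCc1ccccc1)[C@@H](c1ccc(OCc2ccccc2)c(OCc2ccccc2)c1)O | intermediate (key-step precursor)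
18 | (2R,3S)-3,7-bis(benzyloxy)-2-[3,4-bis(benzyloxy)phenyl]-5-bromo-3,4-dihydro-2H-chromene | Brc1cc(OCc2ccccc2)cc2c1C[C@H](OCc1ccccc1)[C@@H](c1ccc(OCc3ccccc3)c(OCc3ccccc3)c1)O2 | intermediate (key-step product)
19 | (2R,3S)-3,7-bis(benzyloxy)-2-[3,4-bis(benzyloxy)phenyl]-3,4-dihydro-2H-chromen-5-ol | Oc1cc(OCc2ccccc2)cc2c1C[C@H](OCc1ccccc1)[C@@H](c1ccc(OCc3ccccc3)c(OCc3ccccc3)c1)O2 | intermediate
20 | 3,4,5-tris(benzyloxy)benzoic acid | OC(=O)c1cc(OCc2ccccc2)c(OCc2ccccc2)c(OCc2ccccc2)c1 | starting material
21 | (2R,3S)-3,7-bis(benzyloxy)-2-[3,4-bis(benzyloxy)phenyl]-3,4-dihydro-2H-chromen-5-yl 3,4,5-tris(benzyloxy)benzoate | O=C(Oc1cc(OCc2ccccc2)cc2c1C[C@H](OCc1ccccc1)[C@@H](c1ccc(OCc3ccccc3)c(OCc3ccccc3)c1)O2)c1cc(OCc2ccccc2)c(OCc2ccccc2)c(OCc2ccccc2)c1 | intermediate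
22 | catechin 5-O-gallate, (2R,3S) | O=C(Oc1cc(O)cc2c1C[C@H](O)[C@@H](c1ccc(O)c(O)c1)O2)c1cc(O)c(O)c(O)c1 | target

**Step count**

Total: 13 steps. Longest linear sequence: 12 steps (steps 1–4 and 6–13 from 3,5-dibromophenol; step 5 is a one-step side branch).

**Steps most likely to fail**

Step 10 (key ring closure). Insertion of copper into the hindered, electron-rich C–Br bond may be slow. Hydrodebromination, oxidation of the benzylic alcohol back to the ketone, or intermolecular etherification through the second bromide could then take over. The fallback forms the O1–C2 bond instead and sets out from 17. Deprotonation and exchange of one bromide with n-BuLi (2.1 equiv, THF, −78 °C), trapping with B(OMe)3 and aqueous work-up should give [5-(benzyloxy)-2-[(2S,3R)-2-(benzyloxy)-3-[3,4-bis(benzyloxy)phenyl]-3-hydroxypropyl]-3-bromophenyl]boronic acid F1. Oxidation with H2O2/NaOH should convert it into 5-(benzyloxy)-2-[(2S,3R)-2-(benzyloxy)-3-[3,4-bis(benzyloxy)phenyl]-3-hydroxypropyl]-3-bromophenol F2. Catalytic TsOH (or BF3·OEt2) in CH2Cl2 at 0 °C should then ionise the 3,4-dialkoxybenzylic alcohol, and the phenol should capture the cation anti to the C3 benzyloxy group. This cyclodehydration is expected to favour the 2,3-trans chroman, with any cis isomer removed by chromatography, and the fallback comes back to the route at 18.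

Step 6 (glycolate alkylation). The sodium enolate 11 is thermally fragile and may break down faster than it is alkylated by the di-ortho-substituted benzylic bromide. The fallback takes the C3 stereocentre from the chiral pool and sets out from 3 through aryllithium 4 (generated as in step 2). Transmetalation with MgBr2·OEt2 at −78 °C should give [4-(benzyloxy)-2,6-dibromophenyl]magnesium bromide F3. Copper-catalysed opening (CuI, 10 mol%, −78 → −30 °C) of methyl (S)-glycidate (COC(=O)[C@@H]1CO1) at its CH2 terminus should give methyl (2S)-3-[4-(benzyloxy)-2,6-dibromophenyl]-2-hydroxypropanoate F4 with the stereocentre untouched. O-Benzylation with benzyl 2,2,2-trichloroacetimidate and catalytic TfOH should give methyl (2S)-2-(benzyloxy)-3-[4-(benzyloxy)-2,6-dibromophenyl]propanoate F5. MeNH(OMe)·HCl/i-PrMgCl in THF at −20 °C should convert the ester into the Weinreb amide, and the fallback comes back to the route at 13.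

Step 11 (hydroxylation). Under hot aqueous hydroxide the palladium aryl may be reduced (hydrodebromination), or the product phenoxide may be arylated to a diaryl ether. The fallback goes through boron and sets out from 18. Miyaura borylation (B2pin2, PdCl2(dppf), KOAc, 1,4-dioxane, 90 °C) should give 2-[(2R,3S)-3,7-bis(benzyloxy)-2-[3,4-bis(benzyloxy)phenyl]-3,4-dihydro-2H-chromen-5-yl]-4,4,5,5-tetramethyl-1,3,2-dioxaborolane F6. Mild oxidation with NaBO3·4H2O in THF/H2O at rt should give the phenol, and the fallback comes back to the route at 19.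

**Further compounds**

F1 | step 10 | [5-(benzyloxy)-2-[(2S,3R)-2-(benzyloxy)-3-[3,4-bis(benzyloxy)phenyl]-3-hydroxypropyl]-3-bromophenyl]boronic acid | OB(O)c1cc(OCc2ccccc2)cc(Br)c1C[C@H](OCc1ccccc1)[C@@H](c1ccc(OCc2ccccc2)c(OCc2ccccc2)c1)O
F2 | step 10 | 5-(benzyloxy)-2-[(2S,3R)-2-(benzyloxy)-3-[3,4-bis(benzyloxy)phenyl]-3-hydroxypropyl]-3-bromophenol | Oc1cc(OCc2ccccc2)cc(Br)c1C[C@H](OCc1ccccc1)[C@@H](c1ccc(OCc2ccccc2)c(OCc2ccccc2)c1)O
F3 | step 6 | [4-(benzyloxy)-2,6-dibromophenyl]magnesium bromide | Br[Mg]c1c(Br)cc(OCc2ccccc2)cc1Br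
F4 | step 6 | methyl (2S)-3-[4-(benzyloxy)-2,6-dibromophenyl]-2-hydroxypropanoate | COC(=O)[C@@H](O)Cc1c(Br)cc(OCc2ccccc2)cc1Br
F5 | step 6 | methyl (2S)-2-(benzyloxy)-3-[4-(benzyloxy)-2,6-dibromophenyl]propanoate | COC(=O)[C@@H](OCc1ccccc1)Cc1c(Br)cc(OCc2ccccc2)cc1Br
F6 | step 11 | 2-[(2R,3S)-3,7-bis(benzyloxy)-2-[3,4-bis(benzyloxy)phenyl]-3,4-dihydro-2H-chromen-5-yl]-4,4,5,5-tetramethyl-1,3,2-dioxaborolane | CC1(C)OB(OC1(C)C)c1cc(OCc2ccccc2)cc2c1C[C@H](OCc1ccccc1)[C@@H](c1ccc(OCc3ccccc3)c(OCc3ccccc3)c1)O2
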